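## Structural features

The target, C47H56O16, is a linear tetramer of the type A–B–B–A: two outer butanoylfilicinic acid rings (ring A, a six-membered enolised β-triketone with a quaternary CMe2 carbon and a butanoyl group) and two inner butanoylphloroglucinol rings (ring B, aromatic), joined by three CH2 bridges. Each ring B is fully substituted: C1 carries the central CH2, C3 the butanoyl group, C5 the CH2 that leads to ring A, and C2, C4 and C6 carry hydroxyl groups; ring A is attached through the enol carbon that lies between C–OH and C=O. There is no stereocentre (the CMe2 carbons are not stereogenic), so no configuration has to be set, and rings A are mobile tautomers of which one is drawn. The fragile elements are the CH2 bridges flanked by free hydroxyl groups, which can be opened and redistributed by retro-Michael or retro-Friedel–Crafts paths in hot acid or base, the air-sensitive polyphenolate anions, and the β-triketone acyl groups, which can be lost by retro-Claisen cleavage. The real difficulty is constitutional: each ring B must receive exactly one acyl group and two different CH2 links at defined carbons, and the rings must be joined in the order A–B–B–A without statistical A–A and B–B products. The key step exploits the fact that in ring B the acyl carbon C3 is the neighbour of the hydroxylated carbon C4, with a further oxygen at C2 on its other side: this vicinal C(acyl)/C–O pair is what an aryne C3≡C4 delivers when it takes up butyric acid across the O–C(acyl) bond, and the C2 oxygen decides which end receives which group.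

## Logic of the disconnections

21 ⇒ 16 + two 20. The two bonds between C5 of each ring B and the outer CH2 groups are cut. These symmetry-related bridges are made last so that the sensitive tetramer sees one mild operation only; with the CH2 stored on ring A as an aminomethyl group, ring A is the only electrophile and ring B the only nucleophile. A tetramer becomes one symmetrical dimer and two copies of one monomer. The forward step needs C5 to be the only free nucleophilic carbon of 16 and must run below the temperature at which bridges redistribute.

20 ⇒ 19. The bond between the enol carbon C6 of ring A and the CH2N group is cut. This returns to the parent enolised triketone and a one-carbon iminium electrophile. The forward step must go to completion, since leftover 19 would later give an A–CH2–A dimer.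

19 ⇒ 18. The two C–CH3 bonds at the quaternary carbon are cut, because ring A is an acylphloroglucinol methylated twice at one carbon. The dearomatised ring then comes from an aromatic ketone in one step. The forward step must place both methyl groups on the same carbon and not on the second free carbon or on oxygen.

18 ⇒ 17 + 14. The aryl–C(acyl) bond is cut. All three ring carbons of 17 are equivalent, so only one mono-ketone can form. The forward step must stop after one acylation.

16 ⇒ 15. The four O–CH3 bonds are cut. Methyl ethers carry the C2 and C6 oxygens through the organolithium and fluoride steps, and the C2 methoxy group is the element that steers the aryne. The forward step must cleave four ethers without breaking the central bridge.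

15 ⇒ 13 + two 14 (key disconnection). In each ring B the C3–C(acyl) bond and the C4–O bond are cut. Acyl group and phenol oxygen then both come from 14, the crowded ring needs no electrophilic acylation, and each ring can take up only one acyl group. The forward step needs carboxylate addition at C4 and not C3, and acyl transfer faster than protonation of the aryl anion.

13 ⇒ 11 (through 12). The O–S bonds of the triflates are cut and the oxygens returned to carbamates. The carbamate is the group that placed the silicon; exchanging it for triflate in one flask avoids handling 12. The forward step needs carbamate cleavage under conditions that leave the C–Si bonds alone.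

11 ⇒ 7 (through 8, 9 and 10). The two C3–Si bonds are cut. The carbamate oxygen at C4 and the methoxy group at C2 together mark C3 for lithiation. The forward step needs one lithiation per ring at a ring C–H and none at the central CH2.

7 ⇒ 6. The carbamate C–O bonds are cut, which leads to 6. The forward step is a simple addition to an isocyanate.

6 ⇒ 5. The O–Si bonds are cut. The silyl ether is the group that kept the para oxygen distinct while offering no direction to lithium in the steps before.

5 ⇒ 4. The C–O bond of the carbinol is cut (adjustment of oxidation level). The forward step relies on easy ionisation of the doubly benzylic carbinol.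

4 ⇒ two 2 (through 3). Both aryl–CH bonds are cut. The bridge is formed from an aryl anion defined by its two flanking methoxy groups, which fixes the bridge para to the silyloxy oxygen. The other way, electrophilic bridging of a phloroglucinol triether followed by selective ether cleavage, would have to tell one para methoxy group from two ortho ones on each ring; no dependable control is seen for that, so the para oxygen is kept distinct from the first step. A symmetrical diarylmethane skeleton comes from two molecules of one monomer and a one-carbon ester. The forward step needs lithiation only between the methoxy groups and addition of two aryl units to the ester.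

2 ⇒ 1. The O–Si bond is cut, which leads to commercial 1.

## Other disconnections considered

Alternative 1: The cut runs through each ring A: the bond from the ring carbonyl carbon to the ring CH, the bond from the silyloxy-bearing carbon to the carbon with the CH2 arm, and the bond from the carbonyl carbon to CMe2. In the forward step the bis-cyclobutenone A2 (the B–B core with a 3-ethoxy-4,4-dimethylcyclobutenone on each outer CH2) would be heated with (triisopropylsiloxy)ethyne A3. Four-electron ring opening to a vinylketene, [2+2] addition of the ynol ether, a second ring opening and a six-electron ring closure would give the dimethylcyclohexadienone rings of A1.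
- In its favour: the quaternary CMe2 carbon arrives ready-made, the substitution pattern follows from ketene and ynol ether polarity, and the outer CH2 links exist before ring A does.
- Against it here: A1 has no butanoyl group on rings A, so two C-acylations at hindered positions and the removal of two ethyl enol ethers, two silyl ethers and six benzyl ethers must follow. A2 also presupposes a fully acylated, doubly homologated B–B core, so the ring B problem is untouched.
- Comparison: on structure, the alternative spends its key step on ring A, which the chosen plan obtains in two steps from 17, while the chosen key step addresses the harder ring B pattern. On mechanism, the pericyclic cascade should be as predictable in regiochemistry as the aryne insertion. It is the better plan on certainty of the quaternary carbon (step 11 is less clean) and on avoiding a late bridge-forming coupling (step 13). On step economy it would be clearly longer.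

Alternative 2: The cut runs through each ring B at the C3–C4 bond and the C1–C2 bond. In the forward step the CH2-linked bis-diene A5 (a fourfold silyl enol ether of a bis-β-keto ester) would add twice to the ynone A6 (1-ethoxyhex-1-yn-3-one). Each diene would join its ketene acetal terminus to the alkyne carbon that carries the ketone, and its other terminus, the one attached to the central CH2, to the alkyne carbon that carries the ethoxy group; expulsion of the acetal methoxy group would then aromatise both rings to A4.
- In its favour: rings B, their acyl groups and the central bridge arise from acyclic material in one operation, regiochemistry follows from matched polarity, no strong base meets a diarylmethane, and the C4 oxygen is not cycled through carbamate and triflate.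
- Against it here: A6 is a push–pull alkyne whose ethoxy group lowers its dienophilicity, the reacting diene termini of A5 are substituted and geometry-dependent, A5 is hydrolytically labile, and two cycloadditions must both succeed. A4 still carries ethyl ethers that need a Lewis-acid cleavage comparable to step 9.
- Comparison: on structure, both plans create the C3 acyl/C4 oxygen pair in one event, and the alternative builds the ring as well. It is the better plan on step count to the B–B core. On mechanism, a cycloaddition of a hindered diene with a deactivated alkyne is judged less certain than fluoride-triggered aryne formation from a bench-stable precursor. Regiochemical certainty and the end game are about equal.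

Alternative 3: The cut is the Cα–Cβ bond of each of the four butanoyl chains. In the forward step A8, the tetramer that carries acetyl in place of butanoyl groups and ten MOM ethers, would be deprotonated at its four methyl ketones with LiN(SiMe3)2 A10 and the enolates ethylated with iodoethane A9 to give A7; acid would then take off the ten MOM groups.
- In its favour: a single, well-understood bond type, and the chain length is chosen at the very end, so congeners with other acyl groups would come from one intermediate. On this divergence it is the better plan.
- Against it here: A8 is as hard to assemble as the target itself, so ring construction and bridging are not simplified. Ten MOM ethers must be placed on hindered, chelated hydroxyl groups. Four enolates in one molecule can each be alkylated twice or on oxygen, and incomplete conversion would leave homologues that are hard to separate. The tenfold acidic deprotection exposes the bridges to scrambling.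
- Comparison: on structure it leaves the core problem open. On mechanism it is equal to the chosen plan per site but demands fourfold fidelity. On step economy it adds protection, alkylation and deprotection to a complete tetramer synthesis and is longer.

Key step: step 8

Assumption: rings A are drawn as the dienol–enone tautomer shown for 21 in the compound list, and the target has no stereocentre.

Remark on the structures: the silyl triflate 13 and the ketone 15 carry the substitution pattern of ring B of the target (C3 acyl, C4 oxygen, C5 free). The para oxygen is kept distinct from the first step (3,5-dimethoxyphenol as its silyl ether), the central CH2 comes from ethyl formate, which joins two molecules of the lithiated monomer, and the outer CH2 groups come from an iminium salt.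

## Route

Step 1
Reactants: 1 3,5-dimethoxyphenol
Product: 2 (3,5-dimethoxyphenoxy)triisopropylsilane
Conditions: TIPSCl, imidazole, DMF, rt
Reagents that add atoms: chlorotriisopropylsilane, CC(C)[Si](Cl)(C(C)C)C(C)C
Why: O-Silylation of a phenol; the bulky silyl ether protects the future triflate oxygen and, unlike an alkyl ether or a carbamate, neither coordinates lithium nor leaves room for metalation beside it.

Step 2
Reactants: 2 (3,5-dimethoxyphenoxy)triisopropylsilane (two equivalents)
Product: 4 bis[2,6-dimethoxy-4-(triisopropylsilyloxy)phenyl]methanol, via aryllithium 3 (not isolated)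
Conditions: n-BuLi (1.05 equiv per 2), THF, 0 °C to rt; HCO2Et (0.5 equiv per 2), −78 °C to rt; aq. NH4Cl
Reagents that add atoms: ethyl formate, CCOC=O
Why: Directed ortho-metalation at the only C–H flanked by two methoxy groups, followed by addition of two aryllithium units to one formate ester through the aldehyde, so that two molecules of 2 are joined at one carbinol carbon; the bridge carbon is thereby fixed para to the silyloxy group on both rings.

Step 3
Reactants: 4 bis[2,6-dimethoxy-4-(triisopropylsilyloxy)phenyl]methanol
Product: 5 bis[2,6-dimethoxy-4-(triisopropylsilyloxy)phenyl]methane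
Conditions: Et3SiH, CF3CO2H, CH2Cl2, 0 °C
Reagents that add atoms: none
Why: Ionic hydrogenation; the carbinol ionises to a diarylmethyl cation stabilised by four ortho-methoxy and two para-silyloxy donors, which takes hydride from the silane, and any partial loss of silyl ether is harmless because step 4 removes it.

Step 4
Reactants: 5 bis[2,6-dimethoxy-4-(triisopropylsilyloxy)phenyl]methane
Product: 6 bis(4-hydroxy-2,6-dimethoxyphenyl)methane
Conditions: Bu4NF, THF, 0 °C; aq. NH4Cl
Reagents that add atoms: none
Why: Fluoride cleavage of the aryl silyl ethers, driven by the Si–F bond and the good phenoxide leaving group; methyl ethers and the bridge are inert.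

Step 5
Reactants: 6 bis(4-hydroxy-2,6-dimethoxyphenyl)methane
Product: 7 bis[4-(isopropylcarbamoyloxy)-2,6-dimethoxyphenyl]methane
Conditions: i-PrNCO, Et3N (cat.), CH2Cl2, rt
Reagents that add atoms: isopropyl isocyanate, CC(C)N=C=O
Why: Base-catalysed addition of the phenols to the isocyanate gives the N-monoalkyl carbamates, which can direct lithiation after N-silylation and can later be removed by elimination under mild base.

Step 6
Reactants: 7 bis[4-(isopropylcarbamoyloxy)-2,6-dimethoxyphenyl]methane
Product: 11 bis[4-(isopropylcarbamoyloxy)-2,6-dimethoxy-3-(trimethylsilyl)phenyl]methane, via N-silyl biscarbamate 8 (not isolated), via dilithio biscarbamate 9 (not isolated), via tetrasilyl biscarbamate 10 (not isolated)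
Conditions: TBSOTf, TMEDA, Et2O–THF, 0 °C to rt; n-BuLi (about 1.2 equiv per ring), TMEDA, −78 °C; TMSCl, −78 °C to rt; aq. NaHSO4
Reagents that add atoms: chlorotrimethylsilane, C[Si](C)(C)Cl
Why: Directed ortho-metalation; N-silylation masks the N–H, the N-silyl carbamate and the neighbouring methoxy group together guide lithium to C3 (C3 and C5 are equivalent), one lithiation per ring is expected because a second would place two charges on one ring, and aqueous acid removes the N-silyl groups after C-silylation.

Step 7
Reactants: 11 bis[4-(isopropylcarbamoyloxy)-2,6-dimethoxy-3-(trimethylsilyl)phenyl]methane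
Product: 13 bis[2,6-dimethoxy-4-(trifluoromethanesulfonyloxy)-3-(trimethylsilyl)phenyl]methane, via bis(silylphenol) 12 (not isolated)
Conditions: DBU, Et2NH, MeCN, 40 °C; PhNTf2, rt
Reagents that add atoms: N-phenylbis(trifluoromethanesulfonimide), O=S(=O)(N(c1ccccc1)S(=O)(=O)C(F)(F)F)C(F)(F)F
Why: E1cB cleavage of the N–H carbamate (DBU removes the N–H proton, phenoxide leaves, Et2NH scavenges the isocyanate as a urea) and triflation of the phenoxide in the same flask, so that the protodesilylation-prone ortho-silyl phenol is never isolated.

Step 8
Reactants: 13 bis[2,6-dimethoxy-4-(trifluoromethanesulfonyloxy)-3-(trimethylsilyl)phenyl]methane; 14 butyric acid (two equivalents)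
Product: 15 bis(3-butanoyl-4-hydroxy-2,6-dimethoxyphenyl)methane
Conditions: CsF, THF, 125 °C (sealed tube), 14 in small excess over two equivalents; dil. HCl work-up
Reagents that add atoms: none
Why: On each ring in turn, fluoride takes the trimethylsilyl group off C3 and the triflate on C4 departs, which releases an aryne C3≡C4. The carboxylate CsO2CCH2CH2CH3, formed in the flask from 14 and CsF, adds through oxygen to C4, and the aryl anion created at C3 attacks the carbonyl group of the aryl ester just formed; the four-membered alkoxide opens to the 3-butanoyl phenoxide, which amounts to insertion of the aryne into the O–C(acyl) bond. The closest known reaction type is the σ-bond insertion of arynes into carboxylic acids to give ortho-hydroxyaryl ketones, a relative of the anionic Fries shift. No ring is closed and no stereocentre is formed. The selectivity needed is the direction of carboxylate addition: the C2 methoxy group beside the triple bond polarises and distorts the aryne so that the nucleophile enters at the remote, less hindered C4 and the charge develops at C3 next to the inductively stabilising oxygen; the weaker opposing pull of the C6 methoxy group should not override this. Acyl transfer must also outrun protonation of the aryl anion, which is served by high temperature, an aprotic medium and only a small excess of acid. The two rings are insulated by the CH2 group and should react independently.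

Step 9
Reactants: 15 bis(3-butanoyl-4-hydroxy-2,6-dimethoxyphenyl)methane
Product: 16 bis(3-butanoyl-2,4,6-trihydroxyphenyl)methane
Conditions: BBr3, CH2Cl2, −78 °C to rt; H2O
Reagents that add atoms: none
Why: Lewis-acid cleavage of aryl methyl ethers (boron coordinates to oxygen, bromide attacks the methyl group); the methoxy groups beside the ketones go first through a six-membered boron chelate, and low temperature protects the diarylmethane bridge.

Step 10
Reactants: 17 phloroglucinol; 14 butyric acid
Product: 18 1-(2,4,6-trihydroxyphenyl)butan-1-one
Conditions: BF3·OEt2 (as medium), 80 °C; aq. NaOAc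
Reagents that add atoms: none
Why: Friedel–Crafts C-acylation with the free acid activated by BF3; the three ring carbons are equivalent, and the first ketone deactivates the ring and is tied up as a boron chelate, which favours mono-acylation.

Step 11
Reactants: 18 1-(2,4,6-trihydroxyphenyl)butan-1-one
Product: 19 2-butanoyl-3,5-dihydroxy-4,4-dimethylcyclohexa-2,5-dien-1-one (butanoylfilicinic acid)
Conditions: NaOMe, MeI (about 2 equiv), MeOH, 0 °C to rt
Reagents that add atoms: iodomethane, CI
Why: Dearomative C-methylation of the phloroglucinol polyanion; the second methyl group enters at the carbon already methylated, which is the more electron-rich site, and gives the gem-dimethyl enolised triketone, while limiting the alkylating agent holds back further methylation.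

Step 12
Reactants: 19 2-butanoyl-3,5-dihydroxy-4,4-dimethylcyclohexa-2,5-dien-1-one
Product: 20 2-butanoyl-6-[(dimethylamino)methyl]-3,5-dihydroxy-4,4-dimethylcyclohexa-2,5-dien-1-one
Conditions: [Me2N=CH2]I (slight excess), Et3N, CH2Cl2, 0 °C to rt
Reagents that add atoms: dimethylmethyleneiminium iodide, C=[N+](C)C.[I-]
Why: Mannich reaction of the enolate at its only free ring carbon with a preformed iminium ion; the excess of iminium ion consumes 19 fully, so no ring A dimer can arise later.

Step 13
Reactants: 16 bis(3-butanoyl-2,4,6-trihydroxyphenyl)methane; 20 2-butanoyl-6-[(dimethylamino)methyl]-3,5-dihydroxy-4,4-dimethylcyclohexa-2,5-dien-1-one (two equivalents)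
Product: 21 bis{3-butanoyl-5-[(5-butanoyl-2,4-dihydroxy-3,3-dimethyl-6-oxocyclohexa-1,4-dien-1-yl)methyl]-2,4,6-trihydroxyphenyl}methane (target)
Conditions: MeCN–THF (degassed), 60 °C; dil. HCl work-up
Reagents that add atoms: none
Why: Elimination of dimethylamine from the Mannich base gives the exocyclic methylene triketone, which is captured in a Michael-type Friedel–Crafts alkylation by C5 of each ring B, the only free ring carbon of 16; rearomatisation gives the two outer bridges under mild, nearly neutral conditions.

## Compound list

1 | 3,5-dimethoxyphenol | COc1cc(O)cc(OC)c1 | starting material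
2 | (3,5-dimethoxyphenoxy)triisopropylsilane | COc1cc(O[Si](C(C)C)(C(C)C)C(C)C)cc(OC)c1 | intermediate
3 | [2,6-dimethoxy-4-(triisopropylsilyloxy)phenyl]lithium | [Li]c1c(OC)cc(O[Si](C(C)C)(C(C)C)C(C)C)cc1OC | intermediate
4 | bis[2,6-dimethoxy-4-(triisopropylsilyloxy)phenyl]methanol | COc1cc(O[Si](C(C)C)(C(C)C)C(C)C)cc(OC)c1C(O)c1c(OC)cc(O[Si](C(C)C)(C(C)C)C(C)C)cc1OC | intermediate
5 | bis[2,6-dimethoxy-4-(triisopropylsilyloxy)phenyl]methane | COc1cc(O[Si](C(C)C)(C(C)C)C(C)C)cc(OC)c1Cc1c(OC)cc(O[Si](C(C)C)(C(C)C)C(C)C)cc1OC | intermediate
6 | bis(4-hydroxy-2,6-dimethoxyphenyl)methane | COc1cc(O)cc(OC)c1Cc1c(OC)cc(O)cc1OC | intermediate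
7 | bis[4-(isopropylcarbamoyloxy)-2,6-dimethoxyphenyl]methane | COc1cc(OC(=O)NC(C)C)cc(OC)c1Cc1c(OC)cc(OC(=O)NC(C)C)cc1OC | intermediate
8 | bis{4-[N-(tert-butyldimethylsilyl)-N-isopropylcarbamoyloxy]-2,6-dimethoxyphenyl}methane | COc1cc(OC(=O)N(C(C)C)[Si](C)(C)C(C)(C)C)cc(OC)c1Cc1c(OC)cc(OC(=O)N(C(C)C)[Si](C)(C)C(C)(C)C)cc1OC | intermediate
9 | bis{4-[N-(tert-butyldimethylsilyl)-N-isopropylcarbamoyloxy]-3-lithio-2,6-dimethoxyphenyl}methane | COc1cc(OC(=O)N(C(C)C)[Si](C)(C)C(C)(C)C)c([Li])c(OC)c1Cc1c(OC)cc(OC(=O)N(C(C)C)[Si](C)(C)C(C)(C)C)c([Li])c1OC | intermediate
10 | bis{4-[N-(tert-butyldimethylsilyl)-N-isopropylcarbamoyloxy]-2,6-dimethoxy-3-(trimethylsilyl)phenyl}methane | COc1cc(OC(=O)N(C(C)C)[Si](C)(C)C(C)(C)C)c([Si](C)(C)C)c(OC)c1Cc1c(OC)cc(OC(=O)N(C(C)C)[Si](C)(C)C(C)(C)C)c([Si](C)(C)C)c1OC | intermediate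
11 | bis[4-(isopropylcarbamoyloxy)-2,6-dimethoxy-3-(trimethylsilyl)phenyl]methane | COc1cc(OC(=O)NC(C)C)c([Si](C)(C)C)c(OC)c1Cc1c(OC)cc(OC(=O)NC(C)C)c([Si](C)(C)C)c1OC | intermediate
12 | bis[4-hydroxy-2,6-dimethoxy-3-(trimethylsilyl)phenyl]methane | COc1cc(O)c([Si](C)(C)C)c(OC)c1Cc1c(OC)cc(O)c([Si](C)(C)C)c1OC | intermediate
13 | bis[2,6-dimethoxy-4-(trifluoromethanesulfonyloxy)-3-(trimethylsilyl)phenyl]methane | COc1cc(OS(=O)(=O)C(F)(F)F)c([Si](C)(C)C)c(OC)c1Cc1c(OC)cc(OS(=O)(=O)C(F)(F)F)c([Si](C)(C)C)c1OC | intermediate
14 | butyric acid | CCCC(=O)O | starting material
15 | bis(3-butanoyl-4-hydroxy-2,6-dimethoxyphenyl)methane | CCCC(=O)c1c(O)cc(OC)c(Cc2c(OC)cc(O)c(C(=O)CCC)c2OC)c1OC | intermediate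
16 | bis(3-butanoyl-2,4,6-trihydroxyphenyl)methane | CCCC(=O)c1c(O)cc(O)c(Cc2c(O)cc(O)c(C(=O)CCC)c2O)c1O | intermediate
17 | phloroglucinol | Oc1cc(O)cc(O)c1 | starting material
18 | 1-(2,4,6-trihydroxyphenyl)butan-1-one | CCCC(=O)c1c(O)cc(O)cc1O | intermediate
19 | 2-butanoyl-3,5-dihydroxy-4,4-dimethylcyclohexa-2,5-dien-1-one | CCCC(=O)C1=C(O)C(C)(C)C(O)=CC1=O | intermediate
20 | 2-butanoyl-6-[(dimethylamino)methyl]-3,5-dihydroxy-4,4-dimethylcyclohexa-2,5-dien-1-one | CCCC(=O)C1=C(O)C(C)(C)C(O)=C(CN(C)C)C1=O | intermediate
21 | bis{3-butanoyl-5-[(5-butanoyl-2,4-dihydroxy-3,3-dimethyl-6-oxocyclohexa-1,4-dien-1-yl)methyl]-2,4,6-trihydroxyphenyl}methane | CCCC(=O)C1=C(O)C(C)(C)C(O)=C(Cc2c(O)c(Cc3c(O)c(CC4=C(O)C(C)(C)C(O)=C(C(=O)CCC)C4=O)c(O)c(C(=O)CCC)c3O)c(O)c(C(=O)CCC)c2O)C1=O | target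

## Step count and risks

Total: 13 steps. Longest linear sequence: 10 steps (steps 1 to 9, then step 13); the ring A branch (steps 10 to 12) is three steps.

Least certain steps:

**Step 8 (key step).** The most likely failure is protonation of the aryl anion at C3 before it reaches the ester carbonyl. This would stop at plain O-arylation of butyrate, and it is favoured by any free acid or bifluoride near the anion. A second concern is fluoride-induced loss of silicon by protonation without aryne formation, and a third is arylation of the product phenoxide by a later aryne. Fallback without aryne chemistry: it sets out from 6, which is O-acylated with butyryl chloride (Et3N, DMAP cat., CH2Cl2) to bis(4-butanoyloxy-2,6-dimethoxyphenyl)methane F1. A Fries rearrangement (TiCl4, CH2Cl2, 0 °C to rt, or irradiation at 254 nm) then moves each acyl group to a position ortho to its oxygen. Both ortho positions are equivalent and the para position is occupied by the bridge, so the route is rejoined at 15.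

**Step 6.** Competing deprotonation at the central CH2, whose protons are doubly benzylic, would consume base and give C-silylation at the bridge. A second lithiation of a ring already silylated, or migration of the carbamoyl group to carbon on warming, are further concerns. The site between carbamate and methoxy is expected to be kinetically preferred at −78 °C, but the margin is not known for this substrate. Fallback that needs no deprotonation: it sets out from 6, which is brominated once per ring ortho to the hydroxyl group (N-bromosuccinimide, CH2Cl2, −78 °C) to bis(3-bromo-4-hydroxy-2,6-dimethoxyphenyl)methane F2. Hexamethyldisilazane converts F2 into bis[3-bromo-2,6-dimethoxy-4-(trimethylsilyloxy)phenyl]methane F3. Bromine–lithium exchange with n-BuLi at −78 °C triggers the 1,3 shift of silicon from oxygen to carbon (retro-Brook rearrangement), and the resulting dilithium salt of 12 is triflated with Tf2O, rejoining the route at 13.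

**Step 13.** Redistribution of methylene bridges by reversible retro-Michael cleavage could give A–CH2–A and B-rich products, and the coupling could stop at the trimer after one alkylation. Both are favoured by long heating and by the basic amine set free. Fallback with reversed polarity: it sets out from 16, which is aminomethylated at C5 and C5' with bis(dimethylamino)methane (dioxane, rt to 40 °C) to bis{3-butanoyl-5-[(dimethylamino)methyl]-2,4,6-trihydroxyphenyl}methane F4. Heating F4 with two equivalents of 19 should generate an ortho-quinone methide on each ring B, which is captured by the enol carbon of 19, rejoining the route at 21.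

**Step 11.** Under-methylation, methylation at both free ring carbons, O-methylation and further methylation to tri- and tetramethyl products all compete, because every intermediate is itself a reactive enolate. Fallback that blocks the second carbon: it sets out from 18, which is acylated a second time (14, BF3·OEt2, 90 °C) to 2,4-dibutanoylphloroglucinol F5. Methylation (NaOMe, MeI, MeOH) can then occur only at the single free carbon and gives 2,4-dibutanoyl-3,5-dihydroxy-6,6-dimethylcyclohexa-2,4-dien-1-one F6. Retro-Claisen removal of one of its two equivalent acyl groups (aqueous H2SO4, moderate temperature, stopped at the mono-acyl stage) rejoins the route at 19.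

## Further compounds

F1 | step 8 | bis(4-butanoyloxy-2,6-dimethoxyphenyl)methane | CCCC(=O)Oc1cc(OC)c(Cc2c(OC)cc(OC(=O)CCC)cc2OC)c(OC)c1
F2 | step 6 | bis(3-bromo-4-hydroxy-2,6-dimethoxyphenyl)methane | COc1cc(O)c(Br)c(OC)c1Cc1c(OC)cc(O)c(Br)c1OC
F3 | step 6 | bis[3-bromo-2,6-dimethoxy-4-(trimethylsilyloxy)phenyl]methane | COc1cc(O[Si](C)(C)C)c(Br)c(OC)c1Cc1c(OC)cc(O[Si](C)(C)C)c(Br)c1OC
F4 | step 13 | bis{3-butanoyl-5-[(dimethylamino)methyl]-2,4,6-trihydroxyphenyl}methane | CCCC(=O)c1c(O)c(CN(C)C)c(O)c(Cc2c(O)c(CN(C)C)c(O)c(C(=O)CCC)c2O)c1O
F5 | step 11 | 2,4-dibutanoylphloroglucinol | CCCC(=O)c1c(O)cc(O)c(C(=O)CCC)c1O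
F6 | step 11 | 2,4-dibutanoyl-3,5-dihydroxy-6,6-dimethylcyclohexa-2,4-dien-1-one | CCCC(=O)C1=C(O)C(C(=O)CCC)=C(O)C(C)(C)C1=O
A1 | alternative 1 | hexabenzyl tetramer with rings A as ethyl and triisopropylsilyl enol ethers | CCOC1=C(Cc2c(OCc3ccccc3)c(Cc3c(OCc4ccccc4)c(CC4=C(OCC)C(C)(C)C(=O)C=C4O[Si](C(C)C)(C(C)C)C(C)C)c(OCc4ccccc4)c(C(=O)CCC)c3OCc3ccccc3)c(OCc3ccccc3)c(C(=O)CCC)c2OCc2ccccc2)C(O[Si](C(C)C)(C(C)C)C(C)C)=CC(=O)C1(C)C
A2 | alternative 1 | hexabenzyl B–B core bearing a 3-ethoxy-4,4-dimethylcyclobut-2-en-1-on-2-ylmethyl group on C5 of each ring B | CCOC1=C(Cc2c(OCc3ccccc3)c(Cc3c(OCc4ccccc4)c(CC4=C(OCC)C(C)(C)C4=O)c(OCc4ccccc4)c(C(=O)CCC)c3OCc3ccccc3)c(OCc3ccccc3)c(C(=O)CCC)c2OCc2ccccc2)C(=O)C1(C)C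
A3 | alternative 1 | (triisopropylsiloxy)ethyne | C#CO[Si](C(C)C)(C(C)C)C(C)C
A4 | alternative 2 | bis(3-butanoyl-2-ethoxy-4,6-dihydroxyphenyl)methane | CCCC(=O)c1c(O)cc(O)c(Cc2c(O)cc(O)c(C(=O)CCC)c2OCC)c1OCC
A5 | alternative 2 | 1,9-dimethoxy-1,3,7,9-tetrakis(trimethylsilyloxy)nona-1,3,6,8-tetraene | COC(O[Si](C)(C)C)=CC(O[Si](C)(C)C)=CCC=C(O[Si](C)(C)C)C=C(OC)O[Si](C)(C)C
A6 | alternative 2 | 1-ethoxyhex-1-yn-3-one | CCOC#CC(=O)CCC
A7 | alternative 3 | deca-MOM ether of the target | CCCC(=O)C1=C(OCOC)C(C)(C)C(OCOC)=C(Cc2c(OCOC)c(Cc3c(OCOC)c(CC4=C(OCOC)C(C)(C)C(OCOC)=C(C(=O)CCC)C4=O)c(OCOC)c(C(=O)CCC)c3OCOC)c(OCOC)c(C(=O)CCC)c2OCOC)C1=O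
A8 | alternative 3 | deca-MOM ether of the tetra-acetyl congener | CC(=O)C1=C(OCOC)C(C)(C)C(OCOC)=C(Cc2c(OCOC)c(Cc3c(OCOC)c(CC4=C(OCOC)C(C)(C)C(OCOC)=C(C(C)=O)C4=O)c(OCOC)c(C(C)=O)c3OCOC)c(OCOC)c(C(C)=O)c2OCOC)C1=O
A9 | alternative 3 | iodoethane | CCI
A10 | alternative 3 | lithium bis(trimethylsilyl)amide, LiN(SiMe3)2 | [Li]N([Si](C)(C)C)[Si](C)(C)C
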